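## The problem

The target is a bicyclo[3.3.1]nonane-2,4,9-trione. Ring A (C1–C5 with C9) and ring B (C1, C8, C7, C6, C5 with C9) share the C9 ketone, so both α-carbons of that ketone, C1 and C5, are quaternary bridgeheads, and C1 also sits next to the quaternary C8. Ring B carries three stereocentres (C1, C5, C7). The bicycle forces the C1–C2 and C5–C4 bonds to be cis and 1,3-diaxial on ring B, and both are trans to the equatorial C7 prenyl group. The one relationship to be set is therefore "both ring A arms anti to the C7 substituent", which C7 can control through the ring B chair if each arm is the last group to enter its carbon. C7 has no controller and must come from an enantioselective step. The (S)-carbinol of the C5 side chain is too remote for ring control and must be brought in enantiopure together with its E-trisubstituted olefin. Three prenyl-type olefins and an allylic alcohol exclude hydrogenation, strong protic or Lewis acids and electrophilic halogen; the catechol is oxidation-prone; the enolised β-triketone cyclises onto neighbouring prenyl groups in acid, and its central carbon C3 is hard to acylate once the bicycle exists. The array C2(=O)–C3(aroyl)=C4(OH) is the hydrolysed form of a 4-acyl-5-arylisoxazole (C4 bound to nitrogen, C3 bearing the acyl group, the aroyl carbon bound to oxygen). Ring A and the aroyl group can thus be made together from a nitrile oxide on C5 and an aryl ynone on C1.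

## Retrosynthesis

Atom labels C1–C9 are those of the bicyclic core of target 33 and are kept for all ring B intermediates.

**33 ⇒ 32 ⇒ 31 ⇒ 30.** No skeletal bond is cut. The side-chain silyl ether is removed last (32), the C4 oxygen is traced back to the nitrogen of enaminone 31, and 31 to isoxazole 30 by restoring the N–O bond. This is preferred to late C3 aroylation of a bare trione, which is the weak step of most routes to such compounds. The forward steps must open the N–O bond without touching olefins and exchange NH2 for OH without acid.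

**30 ⇒ 28 (through nitrile oxide 29).** The C3–C4 bond and the O–C(aryl) bond are cut together. Compared with cutting C2–C3 or C4–C5 alone, this removes ring A, the heterocycle and the aroyl problem in one operation and leaves a monocyclic cyclohexanone. The forward cycloaddition needs only the two arms cis on ring B and a mild oxidant for the aldoxime.

**28 ⇒ 27 ⇒ 26 ⇒ 19 + 24.** The oxime is made last from aldehyde 27, because a free oxime does not survive the oxidants that make the ynone. Ynone and aldehyde come from diol 26 in one oxidation. The C1–C2 bond is cut by an aldol disconnection to ketone 19 and ynal 24. The acyl arm is placed on C1 after the prenyl group so that it enters axially, anti to the axial C8 methyl and trans to C7. The reverse order would put the prenyl group axial.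

**19 ⇒ 18 ⇒ 17.** The C5–C4 bond is cut as an enolate–formaldehyde aldol. The one-carbon arm must enter after the side chain, for the same stereochemical reason as at C1. Carboxylating C5 first and alkylating second would place the side chain axial and lead to the C7-epimeric (endo) series. Hydroxymethyl also reaches the aldehyde by oxidation, so no ester has to be reduced beside a ketone.

**17 ⇒ 9 + 15.** The C5–side chain bond is cut to the kinetic enolate of ketone 9 and allylic bromide 15. The precursor has only the C7 stereocentre, and the forward step needs only regioselective deprotonation at the unhindered C5 methylene.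

**9 ⇒ 6 + 7; 6 ⇒ 5 ⇒ 4 ⇒ 3 ⇒ 1 + 2.** Conjugate addition of methyl to enone 6 and trapping of enolate 8 with prenyl bromide 7 make the C8 gem-dimethyl group and the C1–prenyl bond in one step, with the enolate regiochemistry fixed by the enone. Enone 6 comes from enone 4 by methyl addition (5) and re-oxidation. Enone 4 comes from keto aldehyde 3, the organocatalytic Michael adduct of aldehyde 1 and methyl vinyl ketone 2, which sets C7. Alkylating a 3-alkoxycyclohexenone would be shorter but gives the racemate.

**15 ⇒ 14 ⇒ 13 ⇒ 12 ⇒ 11 ⇒ 10.** The bromide comes from alcohol 14 and acetate 13. The prenyl terminus of 13 is made by cross-metathesis of the allyl group of 12. The carbinol is set by asymmetric allylation of enal 10 (giving 11). Direct prenyl-metal addition to 10 would attack through the γ-carbon and give the reverse-prenyl isomer.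

**24 ⇒ 22 ⇒ 21 ⇒ 20.** The ynal is cut at the formyl carbon to the acetylide from dibromoolefin 22, which comes from silylated aldehyde 21 and 3,4-dihydroxybenzaldehyde 20.

## Roads not taken

**Alternative 1:** The cut is C5–C6 of ring B, traced back to a ring-contracted cis-hydrindane epoxy alcohol A1. In the forward step BF3·OEt2 would open the C4–C5 epoxide of A1 and C6 would shift from C9 to C5, giving bridged hydroxy ketone A2 with the C9 ketone unveiled.
- Merit: the shift is stereospecific, so C5 is set by the epoxide geometry and not by enolate facial selectivity. In this respect it is better than the chosen plan, which relies on substrate-controlled additions at C5 and C1.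
- Weak points: a Lewis acid and a tertiary cation at C5 sit next to the side-chain olefin and two prenyl groups, inviting cation–olefin cyclisation. A1 needs a separate synthesis with five stereocentres. A2 still needs C4 oxidation, acidic ketal removal and the difficult C3 aroylation.
- The chosen plan sets against this the delivery of C2, C3, C4 and the aroyl group at the final oxidation level in the key step, with no Lewis acid near the olefins.

**Alternative 2:** The cut is C4–C5. With Ph3PAuNTf2 (monovalent gold) the C9 silyl enol ether of A3 would attack the terminal alkyne carbon of its C1 ynone in a 6-endo-dig closure to enone A4.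
- Merits: the carbocyclisation has precedent on this skeleton and is catalytic. C5 becomes quaternary in the ring closure, so its configuration follows from C1 and only one bridgehead must be preset. A3 also needs no one-carbon arm or oxime. In stereochemical economy and in the length of the precursor this road is better.
- Weak points: A4 lacks the C4 oxygen and the C3 aroyl group, so enone oxidation and a strongly basic C3 metalation–acylation must follow (four to five steps). The C1 prenyl olefin and the gold-activated alkyne form a 1,6-enyne that can cycloisomerise.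
- The chosen plan pays with a longer precursor but ends ring A fully functionalised.

**Alternative 3:** The cut is C2–C3. With SnCl2 (divalent tin) the diazo carbon of C5 diazoketone A5 would add to the C1 aldehyde, and hydride shift with loss of nitrogen would give trione A6.
- Merits: ring A appears directly as the 2,4-dione under mild conditions. A6 would also allow the aroyl group to be varied late, which the chosen plan does not.
- Weak points: the homologation is reliable for diazo esters and unhindered aldehydes, but here the nucleophile is a diazoketone and the aldehyde is neopentyl. The tin carbenoid can cyclopropanate the side-chain olefin. A5 needs diazomethane chemistry at a neopentyl acid. Both bridgeheads must be preset exactly as in the chosen plan, and C3 aroylation of A6 remains.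
- Stereochemical demands are equal; the chosen plan avoids the late C-acylation.

Key step: step 20

Assumption: 5-methylhex-4-enal (1), (−)-Ipc2B(allyl) solution and O-(tert-butyldimethylsilyl)hydroxylamine are taken as catalogue reagents, and the target is addressed as the C4-enol tautomer of its freely equilibrating β-triketone.

## Route

Step 1
Reactants: 1 5-methylhex-4-enal; 2 but-3-en-2-one (methyl vinyl ketone)
Product: 3 (2S)-2-(3-methylbut-2-en-1-yl)-5-oxohexanal
Conditions: (S)-2-[methoxy(diphenyl)methyl]pyrrolidine (5 mol %), ethyl 3,4-dihydroxybenzoate (20 mol %), neat, 4 °C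
Reagents that add atoms: none
Why: Enamine-catalysed Michael addition of an aldehyde to a vinyl ketone; the E-enamine is attacked on the face away from the diphenyl(methoxy)methyl group, which should give the (S)-configured α-carbon, the later C7.

Step 2
Reactants: 3 (2S)-2-(3-methylbut-2-en-1-yl)-5-oxohexanal
Product: 4 (4S)-4-(3-methylbut-2-en-1-yl)cyclohex-2-en-1-one
Conditions: LiOH·H2O (0.3 equiv), iPrOH, rt
Reagents that add atoms: none
Why: Intramolecular aldol condensation of a 1,5-keto aldehyde (Robinson-type ring closure); the methyl ketone enolate attacks the aldehyde and dehydration gives the enone, the mild base limiting epimerisation of the γ-stereocentre.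

Step 3
Reactants: 4 (4S)-4-(3-methylbut-2-en-1-yl)cyclohex-2-en-1-one
Product: 5 trimethyl{[(3S,4S)-3-methyl-4-(3-methylbut-2-en-1-yl)cyclohex-1-en-1-yl]oxy}silane (3,4-trans)
Conditions: Me2CuLi, TMSCl, THF, −78 °C
Reagents that add atoms: lithium dimethylcuprate, [Li+].C[Cu-]C; chlorotrimethylsilane, C[Si](C)(C)Cl
Why: TMSCl-accelerated conjugate addition of a Gilman cuprate; methyl enters anti to the prenyl group and the enolate is trapped regiospecifically as the silyl enol ether needed for step 4, where the new methyl stereocentre disappears again.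

Step 4
Reactants: 5 trimethyl{[(3S,4S)-3-methyl-4-(3-methylbut-2-en-1-yl)cyclohex-1-en-1-yl]oxy}silane
Product: 6 (4S)-3-methyl-4-(3-methylbut-2-en-1-yl)cyclohex-2-en-1-one
Conditions: Pd(OAc)2 (1.05 equiv), MeCN, rt
Reagents that add atoms: none
Why: Saegusa–Ito oxidation: the enolate of divalent palladium formed from the silyl enol ether undergoes β-hydride elimination toward the methyl-bearing carbon; the trisubstituted prenyl olefin is a poor ligand and should survive.

Step 5
Reactants: 6 (4S)-3-methyl-4-(3-methylbut-2-en-1-yl)cyclohex-2-en-1-one; 7 1-bromo-3-methylbut-2-ene (prenyl bromide)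
Product: 9 (4S)-3,3-dimethyl-2,4-bis(3-methylbut-2-en-1-yl)cyclohexan-1-one as a mixture of C2 epimers, via lithium enolate 8 (not isolated)
Conditions: Me2CuLi, Et2O, −20 → 0 °C; then 7, HMPA, THF, 0 °C → rt
Reagents that add atoms: lithium dimethylcuprate, [Li+].C[Cu-]C
Why: Cuprate conjugate addition followed by enolate alkylation; the addition creates the C8 gem-dimethyl group and a regiodefined enolate at C1, which the allylic bromide alkylates. The C1 configuration is immaterial because C1 is planarised again in step 17.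

Step 6
Reactants: 10 (2E)-3-methyl-4-oxobut-2-en-1-yl acetate [(E)-4-acetoxy-2-methylbut-2-enal]
Product: 11 (2E,4S)-4-hydroxy-3-methylhepta-2,6-dien-1-yl acetate
Conditions: (−)-Ipc2B(allyl), Et2O, −78 °C; then NaBO3·4H2O, THF/H2O, rt
Reagents that add atoms: (−)-B-allyldiisopinocampheylborane, C=CCB([C@@H]1C[C@@H]2C[C@H]([C@H]1C)C2(C)C)[C@@H]1C[C@@H]2C[C@H]([C@H]1C)C2(C)C
Why: Brown asymmetric allylboration through a chair Zimmerman–Traxler transition state; the reagent derived from (+)-α-pinene attacks the Si face of the enal carbonyl in a 1,2-sense and should set the (S)-carbinol. The allylic acetate is inert at −78 °C and to the mild perborate work-up.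

Step 7
Reactants: 11 (2E,4S)-4-hydroxy-3-methylhepta-2,6-dien-1-yl acetate
Product: 12 (2E,4S)-4-[(tert-butyldimethylsilyl)oxy]-3-methylhepta-2,6-dien-1-yl acetate
Conditions: TBSCl, imidazole, DMF, rt
Reagents that add atoms: tert-butyldimethylsilyl chloride, CC(C)(C)[Si](C)(C)Cl
Why: Standard silylation of a secondary alcohol; it differentiates the carbinol from the primary oxygen unmasked in step 9 and prevents allylic alcohol isomerisation during metathesis.

Step 8
Reactants: 12 (2E,4S)-4-[(tert-butyldimethylsilyl)oxy]-3-methylhepta-2,6-dien-1-yl acetate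
Product: 13 (2E,4S)-4-[(tert-butyldimethylsilyl)oxy]-3,7-dimethylocta-2,6-dien-1-yl acetate
Conditions: 2-methylbut-2-ene (excess), (H2IMes)(PCy3)Cl2Ru=CHPh (second-generation Grubbs catalyst, 3 mol %), CH2Cl2, 40 °C
Reagents that add atoms: 2-methylbut-2-ene, CC=C(C)C
Why: Olefin cross-metathesis turns the terminal allyl group into prenyl; the trisubstituted allylic acetate olefin is too hindered to take part.

Step 9
Reactants: 13 (2E,4S)-4-[(tert-butyldimethylsilyl)oxy]-3,7-dimethylocta-2,6-dien-1-yl acetate
Product: 14 (2E,4S)-4-[(tert-butyldimethylsilyl)oxy]-3,7-dimethylocta-2,6-dien-1-ol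
Conditions: K2CO3 (cat.), MeOH, 0 °C → rt
Reagents that add atoms: none
Why: Carbonate-catalysed methanolysis of the acetate (transesterification); the secondary alkyl TBS ether is stable under these conditions.

Step 10
Reactants: 14 (2E,4S)-4-[(tert-butyldimethylsilyl)oxy]-3,7-dimethylocta-2,6-dien-1-ol
Product: 15 (2E,4S)-1-bromo-4-[(tert-butyldimethylsilyl)oxy]-3,7-dimethylocta-2,6-diene
Conditions: CBr4, PPh3, CH2Cl2, 0 °C
Reagents that add atoms: carbon tetrabromide, BrC(Br)(Br)Br
Why: Appel bromination of a primary allylic alcohol under neutral conditions, without allylic transposition or loss of the E geometry.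

Step 11
Reactants: 9 (4S)-3,3-dimethyl-2,4-bis(3-methylbut-2-en-1-yl)cyclohexan-1-one; 15 (2E,4S)-1-bromo-4-[(tert-butyldimethylsilyl)oxy]-3,7-dimethylocta-2,6-diene
Product: 17 all-equatorial C5-alkylated ketone (C1 R, C5 S, C7 R), via kinetic epimer mixture 16 (not isolated)
Conditions: LiN(iPr)2, THF, −78 °C; 15, HMPA, −78 → 0 °C; then NaOMe (cat.), MeOH, rt
Reagents that add atoms: none
Why: Kinetic deprotonation takes place at the unhindered C5 methylene (C1–H is tertiary and neopentyl) and the lithium enolate is alkylated by the allylic bromide. Methoxide equilibration then places the C5 chain and the C1 prenyl group equatorial, cis to the C7 prenyl group (thermodynamic control), so that the C5–H is axial for step 12.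

Step 12
Reactants: 17 all-equatorial C5-alkylated ketone
Product: 18 C5-hydroxymethyl ketone (C1 R, C5 S, C7 R; CH2OH trans to the three chains)
Conditions: LiN(iPr)2, THF, −78 → −40 °C; CH2O (gas, from paraformaldehyde), −78 °C; AcOH
Reagents that add atoms: formaldehyde, C=O
Why: Aldol addition of a lithium enolate to monomeric formaldehyde; the base should remove the axial C5–H and not the C1–H flanked by the gem-dimethyl carbon. Formaldehyde adds along the axial trajectory of the chair that keeps the C7 prenyl equatorial, so the future C4 ends up axial and trans to C7 (substrate control by C7).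

Step 13
Reactants: 18 C5-hydroxymethyl ketone
Product: 19 C5-(triethylsilyloxymethyl) ketone (C1 R, C5 S, C7 R)
Conditions: TESCl, imidazole, DMF, 0 °C
Reagents that add atoms: chlorotriethylsilane, CC[Si](Cl)(CC)CC
Why: Silylation of the primary alcohol; the free β-hydroxy ketone would lose formaldehyde by retro-aldol under the base of step 17, and TES can later be removed beside three TBS ethers.

Step 14
Reactants: 20 3,4-dihydroxybenzaldehyde
Product: 21 3,4-bis[(tert-butyldimethylsilyl)oxy]benzaldehyde
Conditions: TBSCl, imidazole, DMF, rt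
Reagents that add atoms: tert-butyldimethylsilyl chloride, CC(C)(C)[Si](C)(C)Cl
Why: Bis-silylation of the catechol, which protects it against bases and oxidants until the end.

Step 15
Reactants: 21 3,4-bis[(tert-butyldimethylsilyl)oxy]benzaldehyde
Product: 22 4-(2,2-dibromoethenyl)-1,2-bis[(tert-butyldimethylsilyl)oxy]benzene
Conditions: CBr4, PPh3, Zn, CH2Cl2, 0 °C → rt
Reagents that add atoms: carbon tetrabromide, BrC(Br)(Br)Br
Why: First stage of the Corey–Fuchs sequence, a Wittig-type olefination by Ph3P=CBr2.

Step 16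
Reactants: 22 4-(2,2-dibromoethenyl)-1,2-bis[(tert-butyldimethylsilyl)oxy]benzene
Product: 24 3-{3,4-bis[(tert-butyldimethylsilyl)oxy]phenyl}prop-2-ynal, via lithium arylacetylide 23 (not isolated)
Conditions: n-BuLi (2.1 equiv), THF, −78 °C; DMF; inverse quench into cold aq. KH2PO4
Reagents that add atoms: N,N-dimethylformamide, CN(C)C=O
Why: Second stage of the Corey–Fuchs sequence: elimination and bromine–lithium exchange give the acetylide, which DMF formylates. The buffered inverse quench keeps dimethylamine from adding to the ynal.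

Step 17
Reactants: 19 C5-(triethylsilyloxymethyl) ketone; 24 3-{3,4-bis[(tert-butyldimethylsilyl)oxy]phenyl}prop-2-ynal
Product: 26 C1 aldol diol (C1 R, C5 S, C7 R; carbinol epimers), via TES-protected aldol adduct 25 (not isolated)
Conditions: LiN(iPr)2 (1.5 equiv), THF, −78 → 0 °C; 24, −78 °C; AcOH; then PPTS, MeOH, 0 °C → rt
Reagents that add atoms: none
Why: Directed aldol addition; C1–H is the only enolisable position left, and the tetrasubstituted lithium enolate adds to the small, highly electrophilic ynal carbonyl anti to the axial C8 methyl and trans to the C7 prenyl group. The new arm is therefore axial and cis to the C5 arm (C1 set by substrate control; the carbinol epimers converge in step 18). Mild acid then removes only the primary TES ether.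

Step 18
Reactants: 26 C1 aldol diol
Product: 27 C5-formyl C1-ynone (C1 R, C5 S, C7 R)
Conditions: DMP, pyridine, CH2Cl2, 0 °C → rt
Reagents that add atoms: none
Why: Dess–Martin oxidation of the primary and the propargylic alcohol in one operation; the neutral conditions tolerate the non-enolisable 1,3-dicarbonyl arrays, the silyl ethers and the olefins.

Step 19
Reactants: 27 C5-formyl C1-ynone
Product: 28 C5 (E)-aldoxime C1-ynone (C1 R, C5 S, C7 R)
Conditions: NH2OH·HCl, NaOAc, EtOH/THF, 0 °C
Reagents that add atoms: hydroxylamine hydrochloride, NO.Cl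
Why: Oxime condensation; at 0 °C in acetate buffer the aldehyde should condense much faster than hydroxylamine adds to the hindered, electron-rich β-aryl ynone or to the doubly neopentyl C9 ketone.

Step 20
Reactants: 28 C5 (E)-aldoxime C1-ynone
Product: 30 isoxazole-fused bicyclo[3.3.1]nonane-2,9-dione (C1 S, C5 S, C7 R), via nitrile oxide 29 (not isolated)
Conditions: PhI(OAc)2, TFA (cat.), MeOH/CH2Cl2, 0 °C → rt
Reagents that add atoms: none
Why: PhI(OAc)2 dehydrogenates the aldoxime to nitrile oxide 29, which adds across the ynone in a concerted 1,3-dipolar cycloaddition; the closest known reaction type is the intramolecular nitrile oxide–alkyne cycloaddition. Ring A closes six-membered through the C4–C3 bond in a 6-exo-dig sense, and the isoxazole closes five-membered when the dipole oxygen bonds to the aryl-bearing alkyne carbon. No stereocentre is formed. Regiochemistry is fixed by the four-atom tether C5–C9–C1–C2, because the reverse orientation would need a seven-membered bridged ring, and it agrees with the electronic preference of the dipole oxygen for the β-carbon of an ynone. Proximity comes from ring B: with three allylic chains on one face only the chair that keeps them equatorial is populated, and in it nitrile oxide and ynone are 1,3-diaxial. The conjugated alkyne should therefore be engaged before the dipole can dimerise or reach a trisubstituted olefin, and a nitrile oxide on a quaternary carbon dimerises slowly in any case.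

Step 21
Reactants: 30 isoxazole-fused bicyclo[3.3.1]nonane-2,9-dione
Product: 31 4-amino-3-aroylbicyclo[3.3.1]non-3-ene-2,9-dione (enaminone; C1 S, C5 S, C7 R)
Conditions: Mo(CO)6, MeCN/H2O, 80 °C
Reagents that add atoms: none
Why: Reductive N–O cleavage of an isoxazole by Mo(CO)6 (zerovalent molybdenum) and water, a known isoxazole-to-enaminone conversion that leaves olefins, ketones and silyl ethers untouched.

Step 22
Reactants: 31 4-amino-3-aroylbicyclo[3.3.1]non-3-ene-2,9-dione
Product: 32 side-chain O-TBS ether of the target (C1 S, C5 S, C7 R)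
Conditions: KOH, degassed EtOH/H2O, 60 °C, argon; then 1 M HCl to pH 3, 0 °C
Reagents that add atoms: water, O
Why: Hydrolysis of a vinylogous amide by addition–elimination of hydroxide at C4 with loss of ammonia, driven by formation of the stabilised triketone enolate. Base is chosen over acid to avoid cyclisation of the enol oxygen onto prenyl olefins and ionisation of the allylic carbinol; it also cleaves the two aryl silyl ethers.

Step 23
Reactants: 32 side-chain O-TBS ether of the target
Product: 33 (1S,5S,7R)-3-(3,4-dihydroxybenzoyl)-4-hydroxy-5-[(2E,4S)-4-hydroxy-3,7-dimethylocta-2,6-dien-1-yl]-8,8-dimethyl-1,7-bis(3-methylbut-2-en-1-yl)bicyclo[3.3.1]non-3-ene-2,9-dione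
Conditions: HF·pyridine, pyridine, THF, 0 °C → rt
Reagents that add atoms: none
Why: Fluoride-mediated cleavage of the remaining secondary silyl ether under pyridine-buffered conditions that should not ionise the allylic alcohol or promote enol–olefin cyclisation.

## Compound list

In the names below, "side chain" means (2E,4S)-4-[(tert-butyldimethylsilyl)oxy]-3,7-dimethylocta-2,6-dien-1-yl and "Ar" means 3,4-bis[(tert-butyldimethylsilyl)oxy]phenyl.

1 | 5-methylhex-4-enal | CC(C)=CCCC=O | starting material
2 | but-3-en-2-one (methyl vinyl ketone) | CC(=O)C=C | starting material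
3 | (2S)-2-(3-methylbut-2-en-1-yl)-5-oxohexanal | CC(C)=CC[C@@H](C=O)CCC(C)=O | intermediate
4 | (4S)-4-(3-methylbut-2-en-1-yl)cyclohex-2-en-1-one | CC(C)=CC[C@@H]1CCC(=O)C=C1 | intermediate
5 | trimethyl{[(3S,4S)-3-methyl-4-(3-methylbut-2-en-1-yl)cyclohex-1-en-1-yl]oxy}silane (3,4-trans) | CC(C)=CC[C@@H]1CCC(O[Si](C)(C)C)=C[C@H]1C | intermediate
6 | (4S)-3-methyl-4-(3-methylbut-2-en-1-yl)cyclohex-2-en-1-one | CC(C)=CC[C@@H]1CCC(=O)C=C1C | intermediate
7 | 1-bromo-3-methylbut-2-ene (prenyl bromide) | CC(C)=CCBr | starting material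
8 | lithium (4S)-3,3-dimethyl-4-(3-methylbut-2-en-1-yl)cyclohex-1-en-1-olate | CC(C)=CC[C@@H]1CCC([O-])=CC1(C)C.[Li+] | intermediate (not isolated)
9 | (4S)-3,3-dimethyl-2,4-bis(3-methylbut-2-en-1-yl)cyclohexan-1-one, mixture of C2 epimers | CC(C)=CC[C@@H]1CCC(=O)C(CC=C(C)C)C1(C)C | intermediate
10 | (2E)-3-methyl-4-oxobut-2-en-1-yl acetate | CC(=O)OC/C=C(\C)C=O | starting material
11 | (2E,4S)-4-hydroxy-3-methylhepta-2,6-dien-1-yl acetate | CC(=O)OC/C=C(\C)[C@@H](O)CC=C | intermediate
12 | (2E,4S)-4-[(tert-butyldimethylsilyl)oxy]-3-methylhepta-2,6-dien-1-yl acetate | CC(=O)OC/C=C(\C)[C@@H](O[Si](C)(C)C(C)(C)C)CC=C | intermediate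
13 | (2E,4S)-4-[(tert-butyldimethylsilyl)oxy]-3,7-dimethylocta-2,6-dien-1-yl acetate | CC(=O)OC/C=C(\C)[C@@H](O[Si](C)(C)C(C)(C)C)CC=C(C)C | intermediate
14 | (2E,4S)-4-[(tert-butyldimethylsilyl)oxy]-3,7-dimethylocta-2,6-dien-1-ol | OC/C=C(\C)[C@@H](O[Si](C)(C)C(C)(C)C)CC=C(C)C | intermediate
15 | (2E,4S)-1-bromo-4-[(tert-butyldimethylsilyl)oxy]-3,7-dimethylocta-2,6-diene | BrC/C=C(\C)[C@@H](O[Si](C)(C)C(C)(C)C)CC=C(C)C | intermediate
16 | ring B ketone with H and prenyl on C1, H and side chain on C5, prenyl on C7 (R), gem-dimethyl on C8; kinetic mixture of C1/C5 epimers | CC(C)=CC[C@@H]1CC(C/C=C(\C)[C@@H](O[Si](C)(C)C(C)(C)C)CC=C(C)C)C(=O)C(CC=C(C)C)C1(C)C | intermediate (not isolated)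
17 | (2R,4R,6S)-6-(side chain)-3,3-dimethyl-2,4-bis(3-methylbut-2-en-1-yl)cyclohexan-1-one; target labels C1 R, C5 S, C7 R; the three chains cis and equatorial | CC(C)=CC[C@@H]1C[C@H](C/C=C(\C)[C@@H](O[Si](C)(C)C(C)(C)C)CC=C(C)C)C(=O)[C@H](CC=C(C)C)C1(C)C | intermediate
18 | 17 with a hydroxymethyl group on C5, trans to the three chains (C1 R, C5 S, C7 R) | CC(C)=CC[C@@H]1C[C@](CO)(C/C=C(\C)[C@@H](O[Si](C)(C)C(C)(C)C)CC=C(C)C)C(=O)[C@H](CC=C(C)C)C1(C)C | intermediate
19 | triethylsilyl ether of 18 (C1 R, C5 S, C7 R) | CC(C)=CC[C@@H]1C[C@](CO[Si](CC)(CC)CC)(C/C=C(\C)[C@@H](O[Si](C)(C)C(C)(C)C)CC=C(C)C)C(=O)[C@H](CC=C(C)C)C1(C)C | intermediate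
20 | 3,4-dihydroxybenzaldehyde | O=Cc1ccc(O)c(O)c1 | starting material
21 | 3,4-bis[(tert-butyldimethylsilyl)oxy]benzaldehyde | O=Cc1ccc(O[Si](C)(C)C(C)(C)C)c(O[Si](C)(C)C(C)(C)C)c1 | intermediate
22 | 4-(2,2-dibromoethenyl)-1,2-bis[(tert-butyldimethylsilyl)oxy]benzene | BrC(Br)=Cc1ccc(O[Si](C)(C)C(C)(C)C)c(O[Si](C)(C)C(C)(C)C)c1 | intermediate
23 | lithium {3,4-bis[(tert-butyldimethylsilyl)oxy]phenyl}acetylide | [Li+].[C-]#Cc1ccc(O[Si](C)(C)C(C)(C)C)c(O[Si](C)(C)C(C)(C)C)c1 | intermediate (not isolated)
24 | 3-{3,4-bis[(tert-butyldimethylsilyl)oxy]phenyl}prop-2-ynal | O=CC#Cc1ccc(O[Si](C)(C)C(C)(C)C)c(O[Si](C)(C)C(C)(C)C)c1 | intermediate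
25 | 19 carrying on C1, beside prenyl, a 3-Ar-1-hydroxyprop-2-yn-1-yl group cis to the C5 CH2OTES arm (C1 R, C5 S, C7 R; carbinol epimers) | CC(C)=CC[C@@H]1C[C@](CO[Si](CC)(CC)CC)(C/C=C(\C)[C@@H](O[Si](C)(C)C(C)(C)C)CC=C(C)C)C(=O)[C@@](CC=C(C)C)(C(O)C#Cc2ccc(O[Si](C)(C)C(C)(C)C)c(O[Si](C)(C)C(C)(C)C)c2)C1(C)C | intermediate (not isolated)
26 | diol: 25 without the triethylsilyl group (C1 R, C5 S, C7 R; carbinol epimers) | CC(C)=CC[C@@H]1C[C@](CO)(C/C=C(\C)[C@@H](O[Si](C)(C)C(C)(C)C)CC=C(C)C)C(=O)[C@@](CC=C(C)C)(C(O)C#Cc2ccc(O[Si](C)(C)C(C)(C)C)c(O[Si](C)(C)C(C)(C)C)c2)C1(C)C | intermediate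
27 | ring B ketone with formyl and side chain on C5, 3-Ar-propynoyl and prenyl on C1, formyl and ynone cis (C1 R, C5 S, C7 R) | CC(C)=CC[C@@H]1C[C@](C=O)(C/C=C(\C)[C@@H](O[Si](C)(C)C(C)(C)C)CC=C(C)C)C(=O)[C@@](CC=C(C)C)(C(=O)C#Cc2ccc(O[Si](C)(C)C(C)(C)C)c(O[Si](C)(C)C(C)(C)C)c2)C1(C)C | intermediate
28 | (E)-aldoxime of 27 (C1 R, C5 S, C7 R) | CC(C)=CC[C@@H]1C[C@](/C=N/O)(C/C=C(\C)[C@@H](O[Si](C)(C)C(C)(C)C)CC=C(C)C)C(=O)[C@@](CC=C(C)C)(C(=O)C#Cc2ccc(O[Si](C)(C)C(C)(C)C)c(O[Si](C)(C)C(C)(C)C)c2)C1(C)C | intermediate
29 | nitrile oxide derived from 28 (C1 R, C5 S, C7 R) | CC(C)=CC[C@@H]1C[C@](C#[N+][O-])(C/C=C(\C)[C@@H](O[Si](C)(C)C(C)(C)C)CC=C(C)C)C(=O)[C@@](CC=C(C)C)(C(=O)C#Cc2ccc(O[Si](C)(C)C(C)(C)C)c(O[Si](C)(C)C(C)(C)C)c2)C1(C)C | intermediate (not isolated)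
30 | bicyclo[3.3.1]nonane-2,9-dione whose C3–C4 bond is the C4–C3 bond of an isoxazole bearing Ar on the oxygen-bound carbon; prenyl on C1 and C7, side chain on C5, gem-dimethyl on C8 (C1 S, C5 S, C7 R) | CC(C)=CC[C@@H]1C[C@]2(C/C=C(\C)[C@@H](O[Si](C)(C)C(C)(C)C)CC=C(C)C)C(=O)[C@@](CC=C(C)C)(C(=O)c3c2noc3-c4ccc(O[Si](C)(C)C(C)(C)C)c(O[Si](C)(C)C(C)(C)C)c4)C1(C)C | intermediate
31 | (1S,5S,7R)-4-amino-3-(Ar-carbonyl)-5-(side chain)-8,8-dimethyl-1,7-bis(3-methylbut-2-en-1-yl)bicyclo[3.3.1]non-3-ene-2,9-dione | CC(C)=CC[C@@H]1C[C@]2(C/C=C(\C)[C@@H](O[Si](C)(C)C(C)(C)C)CC=C(C)C)C(=O)[C@@](CC=C(C)C)(C(=O)C(C(=O)c3ccc(O[Si](C)(C)C(C)(C)C)c(O[Si](C)(C)C(C)(C)C)c3)=C2N)C1(C)C | intermediate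
32 | (1S,5S,7R)-3-(3,4-dihydroxybenzoyl)-4-hydroxy-5-(side chain)-8,8-dimethyl-1,7-bis(3-methylbut-2-en-1-yl)bicyclo[3.3.1]non-3-ene-2,9-dione | CC(C)=CC[C@@H]1C[C@]2(C/C=C(\C)[C@@H](O[Si](C)(C)C(C)(C)C)CC=C(C)C)C(=O)[C@@](CC=C(C)C)(C(=O)C(C(=O)c3ccc(O)c(O)c3)=C2O)C1(C)C | intermediate
33 | (1S,5S,7R)-3-(3,4-dihydroxybenzoyl)-4-hydroxy-5-[(2E,4S)-4-hydroxy-3,7-dimethylocta-2,6-dien-1-yl]-8,8-dimethyl-1,7-bis(3-methylbut-2-en-1-yl)bicyclo[3.3.1]non-3-ene-2,9-dione | CC(C)=CC[C@@H]1C[C@]2(C/C=C(\C)[C@@H](O)CC=C(C)C)C(=O)[C@@](CC=C(C)C)(C(=O)C(C(=O)c3ccc(O)c(O)c3)=C2O)C1(C)C | target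

## Step count and least certain steps

Total: 23 steps. Longest linear sequence: 15 steps (steps 1–5, 11–13 and 17–23; the side-chain branch through steps 6–13 and 17–23 is equally long).

**Step 20 (key step).** The nitrile oxide may dimerise or be captured by solvent if ring B adopts a twist form in which the ynone does not reach it, and the iodine oxidant may attack the electron-rich arene or an olefin. Fallback: the dipolarophile is changed to an unconjugated, conformationally freer alkyne. Starting from 28, Luche reduction (NaBH4, CeCl3·7H2O, MeOH, −78 °C) of the ynone carbonyl would give the hydroxy aldoxime F1; the C9 ketone is shielded by two quaternary carbons. Oxidation of F1 with PhI(OAc)2 would lead by the same cycloaddition to the isoxazolyl carbinol F2. Dess–Martin oxidation of this carbinol next to the heteroaromatic ring returns to 30.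

**Step 17.** Enolisation of the hindered C1–H may be incomplete, the lithium aldolate may revert on warming, and facial discrimination at C1 may leak because the incoming aldehyde passes the axial C5 arm. Fallback: the C1–C2 bond is made with the smallest electrophile and the alkyne is added as a nucleophile. Starting from 19, the lithium enolate and monomeric formaldehyde would give the C1-hydroxymethyl ketone F3, and Dess–Martin oxidation the C1 aldehyde F4. The arylalkyne F5 (from 22 with n-BuLi, then water) would be lithiated and added to F4 at −78 °C, where the C9 ketone is too hindered to compete. This gives 25, which is desilylated with PPTS in MeOH as in step 17 to return to 26.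

**Step 19.** Conjugate addition of hydroxylamine to the ynone or deformylation of the β-keto aldehyde may compete with oxime formation. Fallback: the oxime is installed, in protected form, before the ynone exists. Starting from 26, TEMPO with PhI(OAc)2 would oxidise only the primary alcohol to the hydroxy aldehyde F6. Condensation with O-(tert-butyldimethylsilyl)hydroxylamine (PPTS cat., MgSO4, CH2Cl2) would give the O-silyl oxime carbinol F7, which has no free N–OH to react with the next oxidant. Dess–Martin oxidation would give the O-silyl oxime ynone F8, and brief treatment with HF·pyridine in pyridine/THF at 0 °C would cleave the labile oxime silyl ether and return to 28.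

**Step 12.** Deprotonation may occur partly at C1, or formaldehyde may approach C5 from the face of the C7 prenyl group if a minor C1-axial epimer of 17 is carried along. Fallback: the enolate is generated from an isolated enol ether instead of by deprotonation. Starting from 17, thermodynamic silylation (TMSCl, NaI, Et3N, MeCN) would give the more substituted C5=C9 silyl enol ether F9, which can be purified. Hydroxymethylation with aqueous formaldehyde and catalytic Sc(OTf)3 in THF (Mukaiyama-type aldol) returns to 18.

**Step 22.** Hydrolysis may stall because the deprotonated vinylogous amide resists hydroxide at the hindered C4, and the free catechol may oxidise in hot base. Fallback: the nitrogen is turned into a better leaving group. Starting from 31, Boc2O with DMAP in MeCN would give the N-Boc enaminone F10. LiOH in THF/H2O at room temperature would then displace tert-butyl carbamate from C4 and cleave the aryl silyl ethers, returning to 32.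

## Further compounds

F1 | step 20 | C5 (E)-aldoxime with a 3-Ar-1-hydroxyprop-2-yn-1-yl group on C1 (ring configuration as in 28; carbinol epimers) | CC(C)=CC[C@@H]1C[C@](/C=N/O)(C/C=C(\C)[C@@H](O[Si](C)(C)C(C)(C)C)CC=C(C)C)C(=O)[C@@](CC=C(C)C)(C(O)C#Cc2ccc(O[Si](C)(C)C(C)(C)C)c(O[Si](C)(C)C(C)(C)C)c2)C1(C)C
F2 | step 20 | C2 carbinol of 30 (isoxazole-fused 2-hydroxybicyclo[3.3.1]nonan-9-one; carbinol epimers) | CC(C)=CC[C@@H]1C[C@]2(C/C=C(\C)[C@@H](O[Si](C)(C)C(C)(C)C)CC=C(C)C)C(=O)[C@@](CC=C(C)C)(C(O)c3c2noc3-c4ccc(O[Si](C)(C)C(C)(C)C)c(O[Si](C)(C)C(C)(C)C)c4)C1(C)C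
F3 | step 17 | 19 with a hydroxymethyl group on C1, cis to the C5 CH2OTES arm | CC(C)=CC[C@@H]1C[C@](CO[Si](CC)(CC)CC)(C/C=C(\C)[C@@H](O[Si](C)(C)C(C)(C)C)CC=C(C)C)C(=O)[C@@](CC=C(C)C)(CO)C1(C)C
F4 | step 17 | 19 with a formyl group on C1, cis to the C5 CH2OTES arm | CC(C)=CC[C@@H]1C[C@](CO[Si](CC)(CC)CC)(C/C=C(\C)[C@@H](O[Si](C)(C)C(C)(C)C)CC=C(C)C)C(=O)[C@@](CC=C(C)C)(C=O)C1(C)C
F5 | step 17 | 4-ethynyl-1,2-bis[(tert-butyldimethylsilyl)oxy]benzene | C#Cc1ccc(O[Si](C)(C)C(C)(C)C)c(O[Si](C)(C)C(C)(C)C)c1
F6 | step 19 | C5-formyl ketone with a 3-Ar-1-hydroxyprop-2-yn-1-yl group on C1 (ring configuration as in 26; carbinol epimers) | CC(C)=CC[C@@H]1C[C@](C=O)(C/C=C(\C)[C@@H](O[Si](C)(C)C(C)(C)C)CC=C(C)C)C(=O)[C@@](CC=C(C)C)(C(O)C#Cc2ccc(O[Si](C)(C)C(C)(C)C)c(O[Si](C)(C)C(C)(C)C)c2)C1(C)C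
F7 | step 19 | O-(tert-butyldimethylsilyl) (E)-oxime of F6 | CC(C)=CC[C@@H]1C[C@](/C=N/O[Si](C)(C)C(C)(C)C)(C/C=C(\C)[C@@H](O[Si](C)(C)C(C)(C)C)CC=C(C)C)C(=O)[C@@](CC=C(C)C)(C(O)C#Cc2ccc(O[Si](C)(C)C(C)(C)C)c(O[Si](C)(C)C(C)(C)C)c2)C1(C)C
F8 | step 19 | O-(tert-butyldimethylsilyl) ether of oxime 28 | CC(C)=CC[C@@H]1C[C@](/C=N/O[Si](C)(C)C(C)(C)C)(C/C=C(\C)[C@@H](O[Si](C)(C)C(C)(C)C)CC=C(C)C)C(=O)[C@@](CC=C(C)C)(C(=O)C#Cc2ccc(O[Si](C)(C)C(C)(C)C)c(O[Si](C)(C)C(C)(C)C)c2)C1(C)C
F9 | step 12 | C5=C9 trimethylsilyl enol ether of 17 | CC(C)=CC[C@@H]1CC(C/C=C(\C)[C@@H](O[Si](C)(C)C(C)(C)C)CC=C(C)C)=C(O[Si](C)(C)C)[C@H](CC=C(C)C)C1(C)C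
F10 | step 22 | N-(tert-butoxycarbonyl) derivative of enaminone 31 | CC(C)=CC[C@@H]1C[C@]2(C/C=C(\C)[C@@H](O[Si](C)(C)C(C)(C)C)CC=C(C)C)C(=O)[C@@](CC=C(C)C)(C(=O)C(C(=O)c3ccc(O[Si](C)(C)C(C)(C)C)c(O[Si](C)(C)C(C)(C)C)c3)=C2NC(=O)OC(C)(C)C)C1(C)C
A1 | alternative 1 | cis-hydrindane C4–C5 epoxide with tertiary C9 alcohol and C2 ethylene ketal | CC(C)=CC[C@@H]1C[C@@]2(O)[C@]3(C/C=C(\C)[C@@H](O[Si](C)(C)C(C)(C)C)CC=C(C)C)O[C@@H]3CC4(OCCO4)[C@@]2(CC=C(C)C)C1(C)C
A2 | alternative 1 | bridged 4-hydroxy-9-ketone with C2 ethylene ketal | CC(C)=CC[C@@H]1C[C@]2(C/C=C(\C)[C@@H](O[Si](C)(C)C(C)(C)C)CC=C(C)C)C(=O)[C@@](CC=C(C)C)(C3(OCCO3)C[C@H]2O)C1(C)C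
A3 | alternative 2 | C9 tert-butyldimethylsilyl enol ether (C5=C9) with a terminal propynoyl group on C1 | CC(C)=CC[C@@H]1CC(C/C=C(\C)[C@@H](O[Si](C)(C)C(C)(C)C)CC=C(C)C)=C(O[Si](C)(C)C(C)(C)C)[C@@](CC=C(C)C)(C(=O)C#C)C1(C)C
A4 | alternative 2 | bicyclo[3.3.1]non-3-ene-2,9-dione | CC(C)=CC[C@@H]1C[C@]2(C/C=C(\C)[C@@H](O[Si](C)(C)C(C)(C)C)CC=C(C)C)C(=O)[C@@](CC=C(C)C)(C(=O)C=C2)C1(C)C
A5 | alternative 3 | ring B ketone with a diazoacetyl group on C5 and a formyl group on C1 | CC(C)=CC[C@@H]1C[C@](C(=O)C=[N+]=[N-])(C/C=C(\C)[C@@H](O[Si](C)(C)C(C)(C)C)CC=C(C)C)C(=O)[C@@](CC=C(C)C)(C=O)C1(C)C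
A6 | alternative 3 | bicyclo[3.3.1]nonane-2,4,9-trione | CC(C)=CC[C@@H]1C[C@]2(C/C=C(\C)[C@@H](O[Si](C)(C)C(C)(C)C)CC=C(C)C)C(=O)[C@@](CC=C(C)C)(C(=O)CC2=O)C1(C)C
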